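**Plan**

Labdane numbering is used: ring A = C1–C5 + C10, ring B = C5–C10, C17 = formyl carbon on C8, C11–C16 = chain on C9, C20 = methyl on C10.
Retrosynthetic cuts: C12–C13 (B-alkyl Suzuki coupling), C8–C17 (Wittig homologation of a C8 ketone), both C4 methyls, C4=C5 (aldol closure of ring A), and finally C1–C10 together with C9–C11.
Enabling feature: C5, C10, C9 and C8 of ring B are the carbonyl, α-, β- and γ-carbons of a 4-oxygenated 2-methylcyclohex-2-enone, so a vinyl group (C11, C12) and a masked butanone arm (C1–C4) can be placed on C9 and C10 in one flask.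
Forward order: ring B is carried as the enone; the three-component coupling follows; ring A closes by vinylsilane unmasking and aldol condensation; thiomethylation and reductive methylation give the gem-dimethyl group and the trans fusion; C3 is reduced; the chain is joined by Suzuki coupling; C8 is oxidised and homologated last.
Stereochemistry: the C8 carbinol comes from asymmetric transfer hydrogenation and directs C9 (anti), which directs C10. C5 is set by dissolving-metal protonation, C3 by axial hydride delivery and the C8 formyl by equilibration; the Z alkene is carried in by the iodoenoate.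

Key step: step 9

Assumption: in step 3 the (S,S) ligand gives the S carbinol, the alkene taking the part of the arene in the aryl ketone model; if the sense proves opposite, the (R,R) ligand is used.

**Route**

Step 1
Reactants: 1 4-methoxy-3-methylphenol
Product: 2 4,4-dimethoxy-3-methylcyclohexa-2,5-dien-1-one
Conditions: PhI(OAc)2, MeOH, 0 °C
Reagents that add atoms: methanol, CO
Why: Oxidative dearomatisation of a para-methoxyphenol with a hypervalent iodine reagent in methanol is the standard entry to quinone monoketals, methanol being captured at the methoxy-bearing carbon.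

Step 2
Reactants: 2 4,4-dimethoxy-3-methylcyclohexa-2,5-dien-1-one
Product: 3 4,4-dimethoxy-3-methylcyclohex-2-en-1-one
Conditions: H2 (1 atm), RhCl(PPh3)3 (cat.), toluene, 25 °C
Reagents that add atoms: none
Why: Homogeneous hydrogenation with RhCl(PPh3)3 is sensitive to alkene substitution, so the disubstituted alkene should be saturated while the methyl-bearing trisubstituted alkene is kept.

Step 3
Reactants: 3 4,4-dimethoxy-3-methylcyclohex-2-en-1-one
Product: 4 (1S)-4,4-dimethoxy-3-methylcyclohex-2-en-1-ol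
Conditions: RuCl(p-cymene)[(S,S)-TsDPEN] (cat.), HCO2Na, Bu4NCl (cat.), CH2Cl2/H2O, 25 °C
Reagents that add atoms: none
Why: Noyori-type asymmetric transfer hydrogenation of a cyclic enone monoketal reduces the carbonyl 1,2 to the allylic alcohol, and the chiral diamine ligand selects the carbonyl face so that the S carbinol (the future C8) is expected.

Step 4
Reactants: 4 (1S)-4,4-dimethoxy-3-methylcyclohex-2-en-1-ol
Product: 5 {[(1S)-4,4-dimethoxy-3-methylcyclohex-2-en-1-yl]oxy}triisopropylsilane
Conditions: i-Pr3SiCl, imidazole, DMAP (cat.), DMF, 40 °C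
Reagents that add atoms: chlorotriisopropylsilane, CC(C)[Si](Cl)(C(C)C)C(C)C
Why: Standard silylation of a secondary allylic alcohol; the triisopropylsilyl ether is chosen because it must later outlast methanolic acid, methoxide and lithium in ammonia.

Step 5
Reactants: 5 {[(1S)-4,4-dimethoxy-3-methylcyclohex-2-en-1-yl]oxy}triisopropylsilane
Product: 6 (4S)-2-methyl-4-[(triisopropylsilyl)oxy]cyclohex-2-en-1-one
Conditions: oxalic acid, THF/H2O, 25 °C
Reagents that add atoms: water, O
Why: Mild acid hydrolysis of a dimethyl ketal unveils the carbonyl next to the methyl-bearing alkene carbon without touching the silyl ether or the carbinol centre.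

Step 6
Reactants: 7 3-(trimethylsilyl)prop-2-yn-1-ol
Product: 9 (2Z)-3-iodo-3-(trimethylsilyl)prop-2-en-1-ol, via cyclic alkenylaluminate 8 (not isolated)
Conditions: NaAlH2(OCH2CH2OMe)2, Et2O, 0 to 25 °C; then I2, THF, −78 °C
Reagents that add atoms: iodine, [I][I]
Why: Hydroxyl-directed trans-hydroalumination of a propargylic alcohol puts aluminium on the silyl-bearing carbon cis to the CH2O group, and iodinolysis of the C–Al bond with retention gives the Z iodide.

Step 7
Reactants: 9 (2Z)-3-iodo-3-(trimethylsilyl)prop-2-en-1-ol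
Product: 10 (2E)-3-(trimethylsilyl)but-2-en-1-ol
Conditions: Me2CuLi (from MeLi and CuI, excess), Et2O, 0 °C
Reagents that add atoms: lithium dimethylcuprate, [Li+].C[Cu-]C
Why: Substitution of an alkenyl iodide by a Gilman cuprate keeps the alkene geometry, so methyl ends cis to CH2OH and the E vinylsilane results.

Step 8
Reactants: 10 (2E)-3-(trimethylsilyl)but-2-en-1-ol
Product: 11 (E)-1-iodo-3-(trimethylsilyl)but-2-ene
Conditions: PPh3, imidazole, I2, CH2Cl2, 0 °C, dark
Reagents that add atoms: iodine, [I][I]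
Why: Appel-type iodination of a primary allylic alcohol proceeds by SN2 displacement of the oxyphosphonium group and leaves the vinylsilane geometry intact.

Step 9
Reactants: 6 (4S)-2-methyl-4-[(triisopropylsilyl)oxy]cyclohex-2-en-1-one, 12 vinylmagnesium bromide, 11 (E)-1-iodo-3-(trimethylsilyl)but-2-ene
Product: 14 (2S,3S,4S)-3-ethenyl-2-methyl-4-[(triisopropylsilyl)oxy]-2-[(2E)-3-(trimethylsilyl)but-2-en-1-yl]cyclohexan-1-one, via bromomagnesium enolate 13 (not isolated)
Conditions: 12 (1.3 equiv), CuBr·SMe2 (10 mol%), THF, −78 to −40 °C; then 11 (2 equiv), DMPU, −40 to 0 °C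
Reagents that add atoms: none
Why: Transmetalation of the Grignard reagent to monovalent copper gives a vinylcopper species that adds 1,4 to the enone at C9 and releases the magnesium enolate 13, whose double bond lies regiospecifically between C5 and C10; DMPU and the allylic iodide then alkylate this enolate at C10 by SN2 attack, creating the quaternary centre. The closest known reaction type is the copper-catalysed conjugate addition of a Grignard reagent to a 4-silyloxycyclohex-2-enone with trapping of the enolate by an allylic halide (three-component coupling). No ring is closed; the two new bonds are C9–C11 and C1–C10. C9 is controlled by the C8 silyloxy group, to which the vinyl group adds anti, and C10 is controlled by the new C9 vinyl group, the electrophile entering from the face away from it so that the C20 methyl ends cis to vinyl. The step needs C- rather than O-alkylation at C10, no enolate equilibration towards C6 and no SN2' attack on the iodide; this is secured by regiospecific enolate generation without any proton source, by DMPU loosening the magnesium enolate, and by the primary allylic iodide whose far terminus is fully substituted.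

Step 10
Reactants: 14 (2S,3S,4S)-3-ethenyl-2-methyl-4-[(triisopropylsilyl)oxy]-2-[(2E)-3-(trimethylsilyl)but-2-en-1-yl]cyclohexan-1-one
Product: 15 (2S,3S,4S)-3-ethenyl-2-methyl-2-{[3-methyl-3-(trimethylsilyl)oxiran-2-yl]methyl}-4-[(triisopropylsilyl)oxy]cyclohexan-1-one
Conditions: mCPBA, NaHCO3, CH2Cl2, 0 °C
Reagents that add atoms: 3-chloroperoxybenzoic acid, OOC(=O)c1cccc(Cl)c1
Why: Prilezhaev epoxidation is fastest at the electron-rich trisubstituted vinylsilane, so the monosubstituted vinyl group and the hindered ketone should be left alone; the epoxide stereocentres are lost in the next step.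

Step 11
Reactants: 15 (2S,3S,4S)-3-ethenyl-2-methyl-2-{[3-methyl-3-(trimethylsilyl)oxiran-2-yl]methyl}-4-[(triisopropylsilyl)oxy]cyclohexan-1-one
Product: 17 (4aS,5S,6S)-5-ethenyl-4a-methyl-6-[(triisopropylsilyl)oxy]-4,4a,5,6,7,8-hexahydronaphthalen-2(3H)-one, via 1,5-diketone 16 (not isolated)
Conditions: H2SO4 (cat.), MeOH/H2O, 25 °C; then NaOMe, MeOH, 60 °C
Reagents that add atoms: water, O
Why: Acid opens the α,β-epoxysilane at the silicon-bearing carbon and Peterson-type loss of trimethylsilanol gives the methyl ketone, after which methoxide closes ring A by intramolecular aldol condensation onto the C5 carbonyl (second stage of a Robinson annulation).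

Step 12
Reactants: 17 (4aS,5S,6S)-5-ethenyl-4a-methyl-6-[(triisopropylsilyl)oxy]-4,4a,5,6,7,8-hexahydronaphthalen-2(3H)-one
Product: 18 (4aS,5S,6S)-5-ethenyl-4a-methyl-1-[(phenylsulfanyl)methyl]-6-[(triisopropylsilyl)oxy]-4,4a,5,6,7,8-hexahydronaphthalen-2(3H)-one
Conditions: PhSH, aq. CH2O, Et3N, EtOH, 80 °C, N2, dark
Reagents that add atoms: formaldehyde, C=O; thiophenol, Sc1ccccc1
Why: Kirk–Petrow thiomethylation functionalises a ring-fused cyclohexenone at its α-carbon (C4) through the dienol, giving the phenylthiomethyl enone.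

Step 13
Reactants: 18 (4aS,5S,6S)-5-ethenyl-4a-methyl-1-[(phenylsulfanyl)methyl]-6-[(triisopropylsilyl)oxy]-4,4a,5,6,7,8-hexahydronaphthalen-2(3H)-one
Product: 19 (4aR,5S,6S,8aS)-5-ethenyl-1,1,4a-trimethyl-6-[(triisopropylsilyl)oxy]octahydronaphthalen-2(1H)-one
Conditions: Li, NH3(l), THF, t-BuOH, −78 to −33 °C; then isoprene; MeI, −33 to 25 °C
Reagents that add atoms: iodomethane, CI
Why: Dissolving-metal reduction cleaves the C–S bond and reduces the enone, axial protonation at C5 giving the trans ring fusion (H5 anti to the C10 methyl), and the regiospecific C3–C4 lithium enolate is methylated at C4 (reductive alkylation), which completes the gem-dimethyl group.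

Step 14
Reactants: 19 (4aR,5S,6S,8aS)-5-ethenyl-1,1,4a-trimethyl-6-[(triisopropylsilyl)oxy]octahydronaphthalen-2(1H)-one
Product: 20 (2R,4aR,5S,6S,8aS)-5-ethenyl-1,1,4a-trimethyl-6-[(triisopropylsilyl)oxy]decahydronaphthalen-2-ol
Conditions: NaBH4, MeOH/THF, 0 °C
Reagents that add atoms: none
Why: Hydride reduction of a 4,4-dimethyl-3-ketone in a trans-decalin, where axial attack from the face opposite the axial C4 methyl should give the equatorial alcohol (2R in 20, C3 of the labdane numbering).

Step 15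
Reactants: 20 (2R,4aR,5S,6S,8aS)-5-ethenyl-1,1,4a-trimethyl-6-[(triisopropylsilyl)oxy]decahydronaphthalen-2-ol
Product: 21 (2R,4aR,5S,6S,8aS)-5-ethenyl-1,1,4a-trimethyl-6-[(triisopropylsilyl)oxy]decahydronaphthalen-2-yl acetate
Conditions: Ac2O, pyridine, DMAP (cat.), CH2Cl2, 25 °C
Reagents that add atoms: acetic anhydride, CC(=O)OC(C)=O
Why: Standard acylation; the acetate shields the C3 hydroxyl during the later oxidation at C8 and leaves in the final methanolysis.

Step 16
Reactants: 22 methyl but-2-ynoate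
Product: 23 methyl (2Z)-3-iodobut-2-enoate
Conditions: NaI, AcOH, 110 °C
Reagents that add atoms: sodium iodide, [Na+].[I-]
Why: Hydroiodination of an ynoate with NaI in acetic acid is an anti addition with iodide at the β-carbon, which gives the Z β-iodoenoate.

Step 17
Reactants: 21 (2R,4aR,5S,6S,8aS)-5-ethenyl-1,1,4a-trimethyl-6-[(triisopropylsilyl)oxy]decahydronaphthalen-2-yl acetate, 23 methyl (2Z)-3-iodobut-2-enoate
Product: 25 methyl (2Z)-5-{(1S,2S,4aS,6R,8aR)-6-acetoxy-5,5,8a-trimethyl-2-[(triisopropylsilyl)oxy]decahydronaphthalen-1-yl}-3-methylpent-2-enoate, via B-alkyl-9-BBN adduct 24 (not isolated)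
Conditions: 9-BBN, THF, 25 °C; then 23, PdCl2(dppf) (cat.), AsPh3 (cat.), Cs2CO3, DMF/H2O, 25 to 50 °C
Reagents that add atoms: none
Why: Anti-Markovnikov hydroboration of the only alkene followed by B-alkyl Suzuki–Miyaura coupling forms C12–C13, and oxidative addition and reductive elimination at zerovalent palladium retain the Z geometry of the iodoenoate.

Step 18
Reactants: 25 methyl (2Z)-5-{(1S,2S,4aS,6R,8aR)-6-acetoxy-5,5,8a-trimethyl-2-[(triisopropylsilyl)oxy]decahydronaphthalen-1-yl}-3-methylpent-2-enoate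
Product: 26 methyl (2Z)-5-[(1S,2S,4aS,6R,8aR)-6-acetoxy-2-hydroxy-5,5,8a-trimethyldecahydronaphthalen-1-yl]-3-methylpent-2-enoate
Conditions: Bu4NF, AcOH, THF, 40 °C
Reagents that add atoms: none
Why: Fluoride-mediated desilylation, buffered with acetic acid so that the acetate and the enoate are not exposed to basic fluoride.

Step 19
Reactants: 26 methyl (2Z)-5-[(1S,2S,4aS,6R,8aR)-6-acetoxy-2-hydroxy-5,5,8a-trimethyldecahydronaphthalen-1-yl]-3-methylpent-2-enoate
Product: 27 methyl (2Z)-5-[(1S,4aS,6R,8aR)-6-acetoxy-5,5,8a-trimethyl-2-oxodecahydronaphthalen-1-yl]-3-methylpent-2-enoate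
Conditions: Dess–Martin periodinane, NaHCO3, CH2Cl2, 25 °C
Reagents that add atoms: none
Why: Dess–Martin oxidation of a secondary alcohol under buffered conditions; C9 next to the new ketone already carries its chain equatorially, the stable arrangement.

Step 20
Reactants: 27 methyl (2Z)-5-[(1S,4aS,6R,8aR)-6-acetoxy-5,5,8a-trimethyl-2-oxodecahydronaphthalen-1-yl]-3-methylpent-2-enoate
Product: 28 methyl (2Z)-5-[(1S,4aS,6R,8aR)-6-acetoxy-2-(methoxymethylidene)-5,5,8a-trimethyldecahydronaphthalen-1-yl]-3-methylpent-2-enoate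
Conditions: MeOCH2PPh3Cl, KN(SiMe3)2, THF, 0 °C; then 27, 0 to 25 °C
Reagents that add atoms: (methoxymethyl)triphenylphosphonium chloride, COC[P+](c1ccccc1)(c1ccccc1)c1ccccc1.[Cl-]
Why: Wittig methoxymethylenation adds C17 at C8 as an enol ether, the phosphonium salt being kept in slight excess over the base so that neither the acetate nor the β,β-disubstituted enoate meets free amide.

Step 21
Reactants: 28 methyl (2Z)-5-[(1S,4aS,6R,8aR)-6-acetoxy-2-(methoxymethylidene)-5,5,8a-trimethyldecahydronaphthalen-1-yl]-3-methylpent-2-enoate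
Product: 30 methyl (2Z)-5-[(1R,2S,4aS,6R,8aS)-2-formyl-6-hydroxy-5,5,8a-trimethyldecahydronaphthalen-1-yl]-3-methylpent-2-enoate, via aldehyde acetate 29 (not isolated)
Conditions: 2 M HCl, THF, 25 °C; then K2CO3, MeOH, 40 °C
Reagents that add atoms: water, O
Why: Enol ether hydrolysis gives the aldehyde, and methanolic carbonate then removes the acetate by transesterification and equilibrates C8 through the enolate to the equatorial formyl group trans to the C9 chain (thermodynamic control, since an axial formyl group would clash with the C10 methyl).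

**Compound list**

1 | 4-methoxy-3-methylphenol | COc1ccc(O)cc1C | starting material
2 | 4,4-dimethoxy-3-methylcyclohexa-2,5-dien-1-one | COC1(OC)C=CC(=O)C=C1C | intermediate
3 | 4,4-dimethoxy-3-methylcyclohex-2-en-1-one | COC1(OC)CCC(=O)C=C1C | intermediate
4 | (1S)-4,4-dimethoxy-3-methylcyclohex-2-en-1-ol | CC1=C[C@@H](O)CCC1(OC)OC | intermediate
5 | {[(1S)-4,4-dimethoxy-3-methylcyclohex-2-en-1-yl]oxy}triisopropylsilane | CC1=C[C@@H](O[Si](C(C)C)(C(C)C)C(C)C)CCC1(OC)OC | intermediate
6 | (4S)-2-methyl-4-[(triisopropylsilyl)oxy]cyclohex-2-en-1-one | CC1=C[C@@H](O[Si](C(C)C)(C(C)C)C(C)C)CCC1=O | intermediate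
7 | 3-(trimethylsilyl)prop-2-yn-1-ol | C[Si](C)(C)C#CCO | starting material
8 | sodium 2,2-bis(2-methoxyethoxy)-3-(trimethylsilyl)-2,5-dihydro-1,2-oxaaluminol-2-uide (cyclic alkenylaluminate) | [Na+].C[Si](C)(C)C1=CCO[Al-]1(OCCOC)OCCOC | intermediate
9 | (2Z)-3-iodo-3-(trimethylsilyl)prop-2-en-1-ol | OC/C=C(\I)[Si](C)(C)C | intermediate
10 | (2E)-3-(trimethylsilyl)but-2-en-1-ol | OC/C=C(\C)[Si](C)(C)C | intermediate
11 | (E)-1-iodo-3-(trimethylsilyl)but-2-ene | IC/C=C(\C)[Si](C)(C)C | intermediate
12 | vinylmagnesium bromide | C=C[Mg]Br | starting material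
13 | bromomagnesium (3S,4S)-3-ethenyl-2-methyl-4-[(triisopropylsilyl)oxy]cyclohex-1-en-1-olate | C=C[C@@H]1[C@@H](O[Si](C(C)C)(C(C)C)C(C)C)CCC(O[Mg]Br)=C1C | intermediate
14 | (2S,3S,4S)-3-ethenyl-2-methyl-4-[(triisopropylsilyl)oxy]-2-[(2E)-3-(trimethylsilyl)but-2-en-1-yl]cyclohexan-1-one (vinyl trans to the silyloxy group, ring methyl cis to vinyl) | C=C[C@@H]1[C@@H](O[Si](C(C)C)(C(C)C)C(C)C)CCC(=O)[C@@]1(C)C/C=C(\C)[Si](C)(C)C | intermediate
15 | (2S,3S,4S)-3-ethenyl-2-methyl-2-{[3-methyl-3-(trimethylsilyl)oxiran-2-yl]methyl}-4-[(triisopropylsilyl)oxy]cyclohexan-1-one (both trans-epoxide diastereomers) | C=C[C@@H]1[C@@H](O[Si](C(C)C)(C(C)C)C(C)C)CCC(=O)[C@@]1(C)CC1OC1(C)[Si](C)(C)C | intermediate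
16 | (2S,3S,4S)-3-ethenyl-2-methyl-2-(3-oxobutyl)-4-[(triisopropylsilyl)oxy]cyclohexan-1-one | C=C[C@@H]1[C@@H](O[Si](C(C)C)(C(C)C)C(C)C)CCC(=O)[C@@]1(C)CCC(C)=O | intermediate
17 | (4aS,5S,6S)-5-ethenyl-4a-methyl-6-[(triisopropylsilyl)oxy]-4,4a,5,6,7,8-hexahydronaphthalen-2(3H)-one | C=C[C@@H]1[C@@H](O[Si](C(C)C)(C(C)C)C(C)C)CCC2=CC(=O)CC[C@@]12C | intermediate
18 | (4aS,5S,6S)-5-ethenyl-4a-methyl-1-[(phenylsulfanyl)methyl]-6-[(triisopropylsilyl)oxy]-4,4a,5,6,7,8-hexahydronaphthalen-2(3H)-one | C=C[C@@H]1[C@@H](O[Si](C(C)C)(C(C)C)C(C)C)CCC2=C(CSc3ccccc3)C(=O)CC[C@@]12C | intermediate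
19 | (4aR,5S,6S,8aS)-5-ethenyl-1,1,4a-trimethyl-6-[(triisopropylsilyl)oxy]octahydronaphthalen-2(1H)-one (trans-decalin) | C=C[C@@H]1[C@@H](O[Si](C(C)C)(C(C)C)C(C)C)CC[C@@H]2C(C)(C)C(=O)CC[C@@]12C | intermediate
20 | (2R,4aR,5S,6S,8aS)-5-ethenyl-1,1,4a-trimethyl-6-[(triisopropylsilyl)oxy]decahydronaphthalen-2-ol | C=C[C@@H]1[C@@H](O[Si](C(C)C)(C(C)C)C(C)C)CC[C@@H]2C(C)(C)[C@H](O)CC[C@@]12C | intermediate
21 | (2R,4aR,5S,6S,8aS)-5-ethenyl-1,1,4a-trimethyl-6-[(triisopropylsilyl)oxy]decahydronaphthalen-2-yl acetate | C=C[C@@H]1[C@@H](O[Si](C(C)C)(C(C)C)C(C)C)CC[C@@H]2C(C)(C)[C@H](OC(C)=O)CC[C@@]12C | intermediate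
22 | methyl but-2-ynoate | CC#CC(=O)OC | starting material
23 | methyl (2Z)-3-iodobut-2-enoate | COC(=O)/C=C(/C)I | intermediate
24 | B-alkyl-9-BBN adduct of 21 (boron on the terminal carbon C12 of the former vinyl group) | C1CCC2CCCC1B2CC[C@@H]1[C@@H](O[Si](C(C)C)(C(C)C)C(C)C)CC[C@@H]2C(C)(C)[C@H](OC(C)=O)CC[C@@]12C | intermediate
25 | methyl (2Z)-5-{(1S,2S,4aS,6R,8aR)-6-acetoxy-5,5,8a-trimethyl-2-[(triisopropylsilyl)oxy]decahydronaphthalen-1-yl}-3-methylpent-2-enoate | COC(=O)/C=C(/C)CC[C@@H]1[C@@H](O[Si](C(C)C)(C(C)C)C(C)C)CC[C@@H]2C(C)(C)[C@H](OC(C)=O)CC[C@@]12C | intermediate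
26 | methyl (2Z)-5-[(1S,2S,4aS,6R,8aR)-6-acetoxy-2-hydroxy-5,5,8a-trimethyldecahydronaphthalen-1-yl]-3-methylpent-2-enoate | COC(=O)/C=C(/C)CC[C@@H]1[C@@H](O)CC[C@@H]2C(C)(C)[C@H](OC(C)=O)CC[C@@]12C | intermediate
27 | methyl (2Z)-5-[(1S,4aS,6R,8aR)-6-acetoxy-5,5,8a-trimethyl-2-oxodecahydronaphthalen-1-yl]-3-methylpent-2-enoate | COC(=O)/C=C(/C)CC[C@@H]1C(=O)CC[C@@H]2C(C)(C)[C@H](OC(C)=O)CC[C@@]12C | intermediate
28 | methyl (2Z)-5-[(1S,4aS,6R,8aR)-6-acetoxy-2-(methoxymethylidene)-5,5,8a-trimethyldecahydronaphthalen-1-yl]-3-methylpent-2-enoate (enol ether as E/Z mixture) | COC(=O)/C=C(/C)CC[C@@H]1C(=COC)CC[C@@H]2C(C)(C)[C@H](OC(C)=O)CC[C@@]12C | intermediate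
29 | methyl (2Z)-5-[(1R,4aS,6R,8aS)-6-acetoxy-2-formyl-5,5,8a-trimethyldecahydronaphthalen-1-yl]-3-methylpent-2-enoate (both epimers at the formyl-bearing carbon) | COC(=O)/C=C(/C)CC[C@@H]1C(C=O)CC[C@@H]2C(C)(C)[C@H](OC(C)=O)CC[C@@]12C | intermediate
30 | methyl (2Z)-5-[(1R,2S,4aS,6R,8aS)-2-formyl-6-hydroxy-5,5,8a-trimethyldecahydronaphthalen-1-yl]-3-methylpent-2-enoate (CNP0188570.1) | COC(=O)/C=C(/C)CC[C@@H]1[C@@H](C=O)CC[C@@H]2C(C)(C)[C@H](O)CC[C@@]12C | target

**Step count and risks**

Total step count: 21. Longest linear sequence: 17 steps (steps 1–5, 9–15, 17–21); steps 6–8 and step 16 are side branches.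

Steps most likely to fail:

1. Step 9. The hindered, tetrasubstituted magnesium enolate may alkylate slowly, so that proton transfer, O-alkylation or coupling of surplus Grignard reagent with the iodide compete. The silyloxy group on the same face as the incoming electrophile may also erode the facial bias at C10. Fallback: setting out from 6 and 12, the conjugate addition is run with CuBr·SMe2 and Me3SiCl in THF at −78 °C, which traps the enolate as the trimethylsilyl enol ether F1; this is isolated. MeLi in THF at 0 °C then cleaves it to the amine-free lithium enolate F2, which is alkylated with 11 in THF/HMPA at −40 °C. The fallback returns to the route at 14.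

2. Step 12. Under the hot thiol conditions, radical addition of thiophenol to the C9 vinyl group can compete with thiomethylation at C4. Fallback: setting out from 17, condensation with pyrrolidine (TsOH cat., benzene, reflux with water removal) gives the dienamine F3. Stork enamine alkylation with MeI in dioxane gives the C4-methylated iminium iodide F4. Hydrolysis with aqueous NaOAc/AcOH, with return of the alkene into conjugation, gives the 4-methyl enone F5. F5 is then taken through the lithium/ammonia reduction and MeI trapping of step 13, and the fallback returns to the route at 19.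

3. Step 20. The basic ylide may isomerise or deconjugate the Z enoate through γ-deprotonation, and addition to the hindered C8 ketone may be slow enough for enolisation to dominate. Fallback: setting out from 27, non-basic Takai–Lombardo methylenation (Zn, CH2Br2, TiCl4, THF/CH2Cl2) gives the exocyclic alkene F6. Hydroboration with 9-BBN gives the B-alkyl-9-BBN adduct F7, and oxidation with NaBO3 gives the primary alcohol F8. Dess–Martin oxidation then gives the aldehyde acetate, and the fallback returns to the route at 29, which is carried through the K2CO3/MeOH treatment of step 21.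

**Further compounds**

F1 | step 9 | {[(3S,4S)-3-ethenyl-2-methyl-4-[(triisopropylsilyl)oxy]cyclohex-1-en-1-yl]oxy}trimethylsilane | C=C[C@@H]1[C@@H](O[Si](C(C)C)(C(C)C)C(C)C)CCC(O[Si](C)(C)C)=C1C
F2 | step 9 | lithium (3S,4S)-3-ethenyl-2-methyl-4-[(triisopropylsilyl)oxy]cyclohex-1-en-1-olate | C=C[C@@H]1[C@@H](O[Si](C(C)C)(C(C)C)C(C)C)CCC(O[Li])=C1C
F3 | step 12 | pyrrolidine dienamine of 17 (3-pyrrolidin-1-yl 3,5-diene, labdane numbering) | C=C[C@@H]1[C@@H](O[Si](C(C)C)(C(C)C)C(C)C)CC=C2C=C(N3CCCC3)CC[C@@]12C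
F4 | step 12 | C4-methylated pyrrolidinium (iminium) iodide derived from F3 | C=C[C@@H]1[C@@H](O[Si](C(C)C)(C(C)C)C(C)C)CC=C2C(C)C(=[N+]3CCCC3)CC[C@@]12C.[I-]
F5 | step 12 | (4aS,5S,6S)-5-ethenyl-1,4a-dimethyl-6-[(triisopropylsilyl)oxy]-4,4a,5,6,7,8-hexahydronaphthalen-2(3H)-one | C=C[C@@H]1[C@@H](O[Si](C(C)C)(C(C)C)C(C)C)CCC2=C(C)C(=O)CC[C@@]12C
F6 | step 20 | methyl (2Z)-5-[(1R,4aS,6R,8aS)-6-acetoxy-5,5,8a-trimethyl-2-methylidenedecahydronaphthalen-1-yl]-3-methylpent-2-enoate | COC(=O)/C=C(/C)CC[C@@H]1C(=C)CC[C@@H]2C(C)(C)[C@H](OC(C)=O)CC[C@@]12C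
F7 | step 20 | B-alkyl-9-BBN adduct of F6 (boron on C17) | COC(=O)/C=C(/C)CC[C@@H]1C(CB3C4CCCC3CCC4)CC[C@@H]2C(C)(C)[C@H](OC(C)=O)CC[C@@]12C
F8 | step 20 | methyl (2Z)-5-[(1R,4aS,6R,8aS)-6-acetoxy-2-(hydroxymethyl)-5,5,8a-trimethyldecahydronaphthalen-1-yl]-3-methylpent-2-enoate (epimers at the hydroxymethyl-bearing carbon) | COC(=O)/C=C(/C)CC[C@@H]1C(CO)CC[C@@H]2C(C)(C)[C@H](OC(C)=O)CC[C@@]12C
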